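**Strategy.** The target is a meso 2,5-diaryl-3,4-bis(acetoxymethyl)tetrahydrofuran. A mirror plane through O1 and the midpoint of C3–C4 makes the bonds C2–C3 and C5–C4 equivalent. Everything rests on cutting both. This leaves a symmetric 1,3-diaryl carbonyl ylide (C2–O1–C5) and a cis four-carbon dipolarophile (C3–C4 with both side-chain carbons). In one operation a photoredox-triggered [3+2] cycloaddition closes the tetrahydrofuran ring, forms both C–C bonds and sets all four stereocentres. The precursor looks unlike the product: a racemic trans-2,3-diaryloxirane, whose C–C bond is broken, and maleic anhydride, whose temporary ring locks the 3,4-cis relation. Reduction, acetylation and debenzylation finish the synthesis.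

Key step: step 2

Remark on the chemistry: the (2S,3R,4S,5R) array with pairwise identical substituents is meso (2,3-trans, 3,4-cis, 4,5-trans, 2,5-cis), so only relative configuration has to be controlled. Compounds 1, 2 and 5 are taken as catalogue items. Ring numbering throughout is O1, C2 (aryl), C3, C4, C5 (aryl).

Step 1
Reactants: 1 3,4-bis(benzyloxy)benzyl chloride; 2 3,4-bis(benzyloxy)benzaldehyde
Product: 4 rac-trans-2,3-bis[3,4-bis(benzyloxy)phenyl]oxirane, via sulfonium chloride 3 (not isolated)
Conditions: 1, tetrahydrothiophene (1.5 equiv), MeCN, rt; then 2, powdered KOH (2 equiv), MeCN–H2O 9:1, 0 °C to rt; crystallisation or Et3N-deactivated silica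
Reagents that add atoms: tetrahydrothiophene, C1CCSC1 (its atoms are held only in intermediate 3 and leave again on ring closure)
Why: S-alkylation followed by Corey–Chaykovsky-type epoxidation with a semistabilised benzylic sulfonium ylide, in which reversible betaine formation favours the trans-oxirane (racemic); its two stereocentres are erased in step 2, so their control is not critical.

Step 2
Reactants: 4 rac-trans-2,3-bis[3,4-bis(benzyloxy)phenyl]oxirane; 5 maleic anhydride
Product: 7 meso exo adduct (3aR,4R,6S,6aS)-4,6-bis[3,4-bis(benzyloxy)phenyl]tetrahydro-1H,3H-furo[3,4-c]furan-1,3-dione, via carbonyl ylide 6 (not isolated)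
Conditions: 5 (freshly sublimed, 3 equiv), 4-mesityl-2,6-di-p-tolylpyrylium tetrafluoroborate (5 mol %), 4 Å MS, degassed CH2Cl2, blue LEDs (about 450 nm), 0 °C
Reagents that add atoms: none
Why: The excited pyrylium salt oxidises a dialkoxyaryl ring of 4 by single-electron transfer, the oxirane radical cation breaks its C–C bond, and back electron transfer from the pyranyl radical gives the neutral 1,3-diaryl carbonyl ylide 6, which adds to 5 in a concerted suprafacial 1,3-dipolar cycloaddition that forms C2–C3 and C5–C4 together. The closest known reaction type is the photoinduced-electron-transfer (photoredox) carbonyl ylide cycloaddition of 2,3-diaryloxiranes with electron-poor alkenes. The tetrahydrofuran ring is closed by this intermolecular [3+2] (4π+2π) cycloaddition and emerges cis-fused to the temporary anhydride ring brought in by 5. C2 and C5 become cis because the ylide reacts from its least hindered E,E (W-shaped) geometry, C3 and C4 become cis because the Z-alkene of 5 is locked in a ring and adds suprafacially, and the 2,3-trans and 4,5-trans relations come from exo approach, in which the anhydride lies under the two inward ylide hydrogens and away from the two bulky aryl groups. The step needs C–C over C–O scission of the oxirane (secured by a donor aryl group on each oxirane carbon), capture of the ylide faster than its reclosure (secured by the low LUMO and the excess of 5), and exo over endo approach (secured only by sterics). Product 7 is meso, so no absolute control is required.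

Step 3
Reactants: 7 meso exo adduct (cis-fused anhydride)
Product: 8 meso-{(2R,3S,4R,5S)-2,5-bis[3,4-bis(benzyloxy)phenyl]tetrahydrofuran-3,4-diyl}dimethanol
Conditions: LiAlH4 (4 equiv), THF, 0 °C to 50 °C; Fieser work-up (H2O, 15% aq NaOH, H2O)
Reagents that add atoms: none
Why: Exhaustive LiAlH4 reduction of a cyclic anhydride (via the lactone) touches no stereocentre, the cis-fused bicycle resists α-epimerisation, and the basic work-up avoids acid-induced ionisation of the benzylic C–O bonds.

Step 4
Reactants: 8 meso diol
Product: 9 meso-{(2R,3S,4R,5S)-2,5-bis[3,4-bis(benzyloxy)phenyl]tetrahydrofuran-3,4-diyl}bis(methylene) diacetate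
Conditions: Ac2O (3 equiv), pyridine, DMAP (cat.), CH2Cl2, 0 °C to rt
Reagents that add atoms: acetic anhydride, CC(=O)OC(C)=O
Why: DMAP-catalysed O-acetylation (nucleophilic acyl substitution) of two unhindered primary alcohols runs under basic conditions that leave the benzylic ethers and all stereocentres untouched.

Step 5
Reactants: 9 meso tetrabenzyl diacetate
Product: 10 target, meso-{(2R,3S,4R,5S)-2,5-bis(3,4-dihydroxyphenyl)tetrahydrofuran-3,4-diyl}bis(methylene) diacetate (identical with the 2S,3R,4S,5R notation)
Conditions: H2 (1 atm), 10% Pd/C, EtOAc, rt, stopped at full debenzylation; filtration under argon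
Reagents that add atoms: none
Why: Heterogeneous catalytic hydrogenolysis cleaves the four unhindered aryl benzyl ethers far faster than the hindered secondary ring C–O bonds in a neutral aprotic medium, and the acetates and stereocentres are unaffected.

**Compound list**
1 | 3,4-bis(benzyloxy)benzyl chloride | ClCc1ccc(OCc2ccccc2)c(OCc2ccccc2)c1 | starting material
2 | 3,4-bis(benzyloxy)benzaldehyde | O=Cc1ccc(OCc2ccccc2)c(OCc2ccccc2)c1 | starting material
3 | 1-[3,4-bis(benzyloxy)benzyl]tetrahydrothiophenium chloride | [Cl-].C1CC[S+](C1)Cc1ccc(OCc2ccccc2)c(OCc2ccccc2)c1 | intermediate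
4 | rac-trans-2,3-bis[3,4-bis(benzyloxy)phenyl]oxirane (2R,3R enantiomer drawn) | O1[C@H](c2ccc(OCc3ccccc3)c(OCc3ccccc3)c2)[C@H]1c1ccc(OCc2ccccc2)c(OCc2ccccc2)c1 | intermediate
5 | maleic anhydride | O=C1C=CC(=O)O1 | starting material
6 | (E,E)-1,3-bis[3,4-bis(benzyloxy)phenyl] carbonyl ylide | C(c1ccccc1)Oc1ccc(/C=[O+]/[CH-]c2ccc(OCc3ccccc3)c(OCc3ccccc3)c2)cc1OCc1ccccc1 | intermediate
7 | meso-(3aR,4R,6S,6aS)-4,6-bis[3,4-bis(benzyloxy)phenyl]tetrahydro-1H,3H-furo[3,4-c]furan-1,3-dione (cis-fused; aryl groups cis to each other, trans to the anhydride ring) | O=C2[C@@H]1[C@H](C(=O)O2)[C@@H](c3ccc(OCc4ccccc4)c(OCc4ccccc4)c3)O[C@H]1c1ccc(OCc2ccccc2)c(OCc2ccccc2)c1 | intermediate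
8 | meso-{(2R,3S,4R,5S)-2,5-bis[3,4-bis(benzyloxy)phenyl]tetrahydrofuran-3,4-diyl}dimethanol | OC[C@@H]1[C@H](CO)[C@@H](c2ccc(OCc3ccccc3)c(OCc3ccccc3)c2)O[C@H]1c1ccc(OCc2ccccc2)c(OCc2ccccc2)c1 | intermediate
9 | meso-{(2R,3S,4R,5S)-2,5-bis[3,4-bis(benzyloxy)phenyl]tetrahydrofuran-3,4-diyl}bis(methylene) diacetate | CC(=O)OC[C@@H]1[C@H](COC(C)=O)[C@@H](c2ccc(OCc3ccccc3)c(OCc3ccccc3)c2)O[C@H]1c1ccc(OCc2ccccc2)c(OCc2ccccc2)c1 | intermediate
10 | meso-{(2R,3S,4R,5S)-2,5-bis(3,4-dihydroxyphenyl)tetrahydrofuran-3,4-diyl}bis(methylene) diacetate (CNP0416169.1) | CC(=O)OC[C@@H]1[C@H](COC(C)=O)[C@@H](c2ccc(O)c(O)c2)O[C@H]1c1ccc(O)c(O)c1 | target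

**Total step count:** 5. **Longest linear sequence:** 5 steps (from 1 or 2 to 10).

**Steps most likely to fail**

Step 2. The risks are poor exo/endo facial selectivity, partial loss of the E,E ylide geometry, and acid-induced rearrangement of the labile oxirane before it is oxidised.
- The fallback moves stereocontrol from kinetic approach control to thermodynamic equilibration.
- It sets out from 4. The cycloaddition is run without regard to selectivity.
- The endo-derived all-cis anhydride F1 (alone or in admixture) is reduced with LiAlH4 to the all-cis diol F2 and acetylated to the all-cis diacetate F3.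
- Catalytic BF3·OEt2 in CH2Cl2 at 0 °C then ionises the electron-rich benzylic C–O bonds reversibly. This equilibrates C2 and C5, while C3 and C4 stay fixed.
- The isomer with each aryl group trans to its neighbouring side chain should be the thermodynamic sink. The sequence comes back to the route at 9.

Step 1. The risks are hydrolysis of the very reactive benzylic chloride or sulfonium salt in the basic aqueous medium, and Meinwald-type rearrangement of the electron-rich oxirane during isolation.
- The fallback sets out from 2 alone.
- McMurry homocoupling with low-valent titanium (TiCl4, Zn, THF, reflux) should give (E)-1,2-bis[3,4-bis(benzyloxy)phenyl]ethene F4.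
- Neutral epoxidation with dimethyldioxirane in acetone–CH2Cl2 at 0 °C leaves only volatile by-product and needs no chromatography. The sequence comes back to the route at 4.

Step 5. The risks are competing hydrogenolytic opening of the doubly benzylic ring C–O bonds once the phenols are freed, and air oxidation of the catechols on work-up.
- The fallback sets out from 9 and replaces reduction by a Lewis-acid-mediated Friedel–Crafts benzyl transfer (BCl3, pentamethylbenzene, CH2Cl2, −78 °C, aqueous quench).
- This should deliver 10 directly without a new intermediate.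
- Any reversible ring ionisation would return the same configuration, because that configuration is the thermodynamically preferred one.

**Further compounds**
F1 | step 2 | meso-(3aR,4S,6R,6aS)-4,6-bis[3,4-bis(benzyloxy)phenyl]tetrahydro-1H,3H-furo[3,4-c]furan-1,3-dione (all-cis endo adduct) | O=C2[C@@H]1[C@H](C(=O)O2)[C@H](c3ccc(OCc4ccccc4)c(OCc4ccccc4)c3)O[C@@H]1c1ccc(OCc2ccccc2)c(OCc2ccccc2)c1
F2 | step 2 | meso-{(2R,3R,4S,5S)-2,5-bis[3,4-bis(benzyloxy)phenyl]tetrahydrofuran-3,4-diyl}dimethanol (all-cis) | OC[C@@H]1[C@H](CO)[C@H](c2ccc(OCc3ccccc3)c(OCc3ccccc3)c2)O[C@@H]1c1ccc(OCc2ccccc2)c(OCc2ccccc2)c1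
F3 | step 2 | meso-{(2R,3R,4S,5S)-2,5-bis[3,4-bis(benzyloxy)phenyl]tetrahydrofuran-3,4-diyl}bis(methylene) diacetate (all-cis) | CC(=O)OC[C@@H]1[C@H](COC(C)=O)[C@H](c2ccc(OCc3ccccc3)c(OCc3ccccc3)c2)O[C@@H]1c1ccc(OCc2ccccc2)c(OCc2ccccc2)c1
F4 | step 1 | (E)-1,2-bis[3,4-bis(benzyloxy)phenyl]ethene | C(c1ccccc1)Oc1ccc(/C=C/c2ccc(OCc3ccccc3)c(OCc3ccccc3)c2)cc1OCc1ccccc1
F0 | step 5 | none | none
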